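The route rests on cutting the O4–C3 bond of the 1,4-dioxane ring. C3 carries the ring oxygen O4 and a CH2OH arm, so it can be read as the branched terminus of a π-allyl, with a vinyl group serving as latent CH2OH. One palladium-catalysed allylic etherification then closes the dioxane ring, forms C3–O4 and sets C3 cis to the C2 aryl group under ligand control. The precursor is a (Z)-4-aryl-4-aryloxybut-2-enyl acetate with the (R)-benzylic ether centre already in place, a free phenol at the future O4, silyl ethers on the A-ring catechol and a dioxolane masking the C7 side chain.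

Key step: step 8

Assumption: the sense of induction of (S,S)-ProPhenol (step 4) is assigned by analogy and is not known for these substrates; if a trial run shows the opposite sense, the enantiomeric ligand is used and nothing else changes. For the Trost ligand (step 8), a trial run settles the choice of enantiomer. (TBS = tert-butyldimethylsilyl; ring positions are numbered O1, C2 (aryl), C3, O4, C5 (OMe), C7 (side chain) throughout.)

Step 1
Reactants: 1 5-hydroxyvanillin (3,4-dihydroxy-5-methoxybenzaldehyde)
Product: 2 4-(allyloxy)-3-hydroxy-5-methoxybenzaldehyde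
Conditions: allyl bromide (1.05 equiv), Li2CO3, DMF, 45 °C
Reagents that add atoms: allyl bromide, C=CCBr
Why: Williamson etherification in which the weak base forms only the most acidic phenoxide (the 4-OH, para to the formyl group and flanked by two oxygens), so one equivalent of allyl bromide should alkylate that oxygen selectively and leave a protecting group that cannot migrate to the neighbouring phenol.

Step 2
Reactants: 2 4-(allyloxy)-3-hydroxy-5-methoxybenzaldehyde
Product: 3 2-[4-(allyloxy)-3-hydroxy-5-methoxyphenyl]-1,3-dioxolane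
Conditions: HOCH2CH2OH (5 equiv), p-TsOH (cat.), toluene, Dean–Stark reflux; Et3N quench
Reagents that add atoms: ethylene glycol, OCCO
Why: Acid-catalysed acetalisation driven by azeotropic removal of water, under which the free meta-phenol and the aryl allyl ether (both ortho positions blocked, temperature far below a Claisen rearrangement) should be inert.

Step 3
Reactants: 1 5-hydroxyvanillin
Product: 4 3,4-bis(tert-butyldimethylsilyloxy)-5-methoxybenzaldehyde
Conditions: TBSCl (2.5 equiv), imidazole, DMF, rt
Reagents that add atoms: tert-butyldimethylsilyl chloride, CC(C)(C)[Si](C)(C)Cl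
Why: Imidazole-mediated silyl ether formation on both phenols, chosen because aryl TBS ethers should survive every later step and come off with buffered fluoride in the last step, so that no free phenol para to C2 exists earlier.

Step 4
Reactants: 4 3,4-bis(TBSO)-5-methoxybenzaldehyde; 5 propargyl acetate (prop-2-yn-1-yl acetate)
Product: 6 (R)-4-[3,4-bis(TBSO)-5-methoxyphenyl]-4-hydroxybut-2-yn-1-yl acetate
Conditions: Me2Zn (3 equiv), (S,S)-ProPhenol (10–20 mol %), Ph3P=O (20–40 mol %), toluene, 0–4 °C; aq. NH4Cl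
Reagents that add atoms: none
Why: Zn–ProPhenol-catalysed asymmetric alkynylation of an aryl aldehyde, in which the dinuclear zinc catalyst should deliver the zinc acetylide to the Si face of the aldehyde and set the (R)-carbinol, while dialkylzinc leaves the acetate (the later allylic leaving group) and the aryl silyl ethers untouched.

Step 5
Reactants: 6 (R)-propargylic alcohol; 3 2-[4-(allyloxy)-3-hydroxy-5-methoxyphenyl]-1,3-dioxolane
Product: 7 (S)-4-[3,4-bis(TBSO)-5-methoxyphenyl]-4-[2-(allyloxy)-5-(1,3-dioxolan-2-yl)-3-methoxyphenoxy]but-2-yn-1-yl acetate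
Conditions: PPh3, DIAD, toluene, −20 → 0 °C
Reagents that add atoms: none
Why: Mitsunobu etherification in which the phenol displaces the oxyphosphonium of the secondary propargylic alcohol with inversion to give the (S)-aryl ether, a non-polar solvent and low temperature being used to favour SN2 over ion-pair pathways.

Step 6
Reactants: 7 (S)-aryl propargyl ether with O-allyl group
Product: 8 (S)-4-[3,4-bis(TBSO)-5-methoxyphenyl]-4-[5-(1,3-dioxolan-2-yl)-2-hydroxy-3-methoxyphenoxy]but-2-yn-1-yl acetate
Conditions: Pd(PPh3)4 (3 mol %), morpholine (3 equiv), THF, rt; Et3N-deactivated silica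
Reagents that add atoms: none
Why: Pd(0)-catalysed deallylation (Tsuji–Trost transfer of the allyl group to morpholine), which should release only the phenol because allyl aryl ethers ionise at room temperature whereas a primary propargylic acetate and the propargylic aryl ether do not; it is placed before the alkyne reduction so that no allylic acetate meets Pd(0) too early.

Step 7
Reactants: 8 (S)-phenol alkyne
Product: 9 (R,Z)-4-[3,4-bis(TBSO)-5-methoxyphenyl]-4-[5-(1,3-dioxolan-2-yl)-2-hydroxy-3-methoxyphenoxy]but-2-en-1-yl acetate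
Conditions: H2 (1 atm), Lindlar catalyst, quinoline, EtOAc, rt
Reagents that add atoms: none
Why: Lindlar semi-hydrogenation, in which syn delivery of H2 on the poisoned palladium surface should give the (Z)-alkene without over-reduction or C–O hydrogenolysis, the benzylic centre being untouched (its descriptor changes from S to R only because alkenyl ranks below aryl whereas the substituted alkynyl ranked above it).

Step 8
Reactants: 9 (R,Z)-allylic acetate with free phenol
Product: 10 cis-(2S,3R)-2-[3,4-bis(TBSO)-5-methoxyphenyl]-7-(1,3-dioxolan-2-yl)-5-methoxy-3-vinyl-2,3-dihydro-1,4-benzodioxine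
Conditions: Pd2(dba)3·CHCl3 (2.5 mol %), DACH-phenyl Trost ligand (7.5 mol %) as the single enantiomer that gives (2S,3R)-10, Et3N (1.2 equiv), degassed CH2Cl2, 0 °C → rt
Reagents that add atoms: none
Why: Intramolecular Tsuji–Trost asymmetric allylic etherification, the reaction type known for 2-vinylchromans and 2-vinyl-1,4-benzodioxanes: Pd(0) ionises the primary acetate to a cationic η3-allyl complex and the ammonium phenoxide adds to the substituted terminus on the face opposite palladium. This closes the six-membered ring in the exo mode (C3–O4 formed, vinyl left outside the ring), whereas addition to the CH2 end would need an eight-membered ring, and C-allylation is excluded because every ortho and para position of the phenol is substituted. The new C3 centre is fixed by which allyl face carries palladium; the anti complex first formed from the Z-alkene should equilibrate by η3–η1–η3 shifts (face exchange through the CH2 end, anti-to-syn through C3) faster than the weakly basic medium lets the phenol attack, so the chiral pocket of the ligand selects the reacting diastereomer (Curtin–Hammett). The selectivity required is cis (2S,3R), against the trans preference of the substrate, and must come from the matched ligand enantiomer. The (R)-benzylic centre should stay intact because acetate is a far better leaving group than the electron-rich aryloxide. Because the acetal-bearing phenoxide is a good nucleophile but a poor leaving group and the run is stopped at full conversion, the product should not re-ionise and drift to trans.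

Step 9
Reactants: 10 cis-3-vinyl benzodioxane
Product: 12 cis-(2S,3R)-2-[3,4-bis(TBSO)-5-methoxyphenyl]-7-(1,3-dioxolan-2-yl)-3-(hydroxymethyl)-5-methoxy-2,3-dihydro-1,4-benzodioxine, via cis-3-carbaldehyde 11 (not isolated)
Conditions: O3, CH2Cl2/MeOH 4:1, Sudan Red 7B, −78 °C; then NaBH4, −78 → 0 °C
Reagents that add atoms: ozone, [O-][O+]=O
Why: Ozonolysis with reductive (NaBH4) work-up, in which the isolated terminal alkene should react far faster than the alkoxyarenes or the acetal C–H when ozone is dosed to the indicator end point, and the α-aryloxy aldehyde is reduced cold as soon as it forms, before it can epimerise at C3 or eliminate the C2 aryloxide.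

Step 10
Reactants: 12 cis-3-(hydroxymethyl) acetal
Product: 13 cis-(2S,3R)-2-[3,4-bis(TBSO)-5-methoxyphenyl]-3-(hydroxymethyl)-5-methoxy-2,3-dihydro-1,4-benzodioxine-7-carbaldehyde
Conditions: PPTS (cat.), acetone/H2O 10:1, rt
Reagents that add atoms: water, O
Why: Acid-catalysed acetal hydrolysis, which should be easy for the dioxolane of a p-alkoxybenzaldehyde under conditions that leave aryl TBS ethers, the primary alcohol and the benzylic ether at C2 intact.

Step 11
Reactants: 13 aldehyde; 14 methyl (triphenylphosphoranylidene)acetate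
Product: 15 methyl (E)-3-{cis-(2S,3R)-2-[3,4-bis(TBSO)-5-methoxyphenyl]-3-(hydroxymethyl)-5-methoxy-2,3-dihydro-1,4-benzodioxin-7-yl}acrylate
Conditions: toluene, 60 °C
Reagents that add atoms: none
Why: Wittig olefination with a stabilised ylide, which should give the (E)-cinnamate, tolerates the free primary alcohol and, with the A-ring phenols silylated, offers no quinone-methide path for opening the dioxane ring.

Step 12
Reactants: 15 (E)-acrylate
Product: 16 (E)-3-{cis-(2S,3R)-2-[3,4-bis(TBSO)-5-methoxyphenyl]-3-(hydroxymethyl)-5-methoxy-2,3-dihydro-1,4-benzodioxin-7-yl}prop-2-en-1-ol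
Conditions: DIBAL-H (4 equiv), CH2Cl2, −78 °C; Rochelle salt
Reagents that add atoms: none
Why: DIBAL-H reduction of the α,β-unsaturated ester by 1,2-hydride delivery, which should give the (E)-allylic alcohol without touching the alkene or the aryl silyl ethers, one equivalent being consumed by the free hydroxyl.

Step 13
Reactants: 16 bis-TBS ether of the target
Product: 17 5-{(2S,3R)-3-(hydroxymethyl)-7-[(E)-3-hydroxyprop-1-en-1-yl]-5-methoxy-2,3-dihydro-1,4-benzodioxin-2-yl}-3-methoxybenzene-1,2-diol (CNP0174261.1)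
Conditions: TBAF (2.5 equiv), AcOH (3 equiv), THF, 0 °C, Ar
Reagents that add atoms: none
Why: Fluoride-mediated desilylation of the two aryl TBS ethers, buffered with acetic acid so that the liberated catechol stays protonated and neither air oxidation nor quinone-methide epimerisation at C2 (now para to a free OH) should set in at 0 °C.

Compound list
1 | 5-hydroxyvanillin (3,4-dihydroxy-5-methoxybenzaldehyde) | COc1cc(C=O)cc(O)c1O | starting material
2 | 4-(allyloxy)-3-hydroxy-5-methoxybenzaldehyde | COc1cc(C=O)cc(O)c1OCC=C | intermediate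
3 | 2-[4-(allyloxy)-3-hydroxy-5-methoxyphenyl]-1,3-dioxolane | COc1cc(C2OCCO2)cc(O)c1OCC=C | intermediate
4 | 3,4-bis(tert-butyldimethylsilyloxy)-5-methoxybenzaldehyde | COc1cc(C=O)cc(O[Si](C)(C)C(C)(C)C)c1O[Si](C)(C)C(C)(C)C | intermediate
5 | propargyl acetate (prop-2-yn-1-yl acetate) | CC(=O)OCC#C | starting material
6 | (R)-4-[3,4-bis(TBSO)-5-methoxyphenyl]-4-hydroxybut-2-yn-1-yl acetate | COc1cc([C@@H](O)C#CCOC(C)=O)cc(O[Si](C)(C)C(C)(C)C)c1O[Si](C)(C)C(C)(C)C | intermediate
7 | (S)-4-[3,4-bis(TBSO)-5-methoxyphenyl]-4-[2-(allyloxy)-5-(1,3-dioxolan-2-yl)-3-methoxyphenoxy]but-2-yn-1-yl acetate | COc1cc([C@H](Oc2cc(C3OCCO3)cc(OC)c2OCC=C)C#CCOC(C)=O)cc(O[Si](C)(C)C(C)(C)C)c1O[Si](C)(C)C(C)(C)C | intermediate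
8 | (S)-4-[3,4-bis(TBSO)-5-methoxyphenyl]-4-[5-(1,3-dioxolan-2-yl)-2-hydroxy-3-methoxyphenoxy]but-2-yn-1-yl acetate | COc1cc([C@H](Oc2cc(C3OCCO3)cc(OC)c2O)C#CCOC(C)=O)cc(O[Si](C)(C)C(C)(C)C)c1O[Si](C)(C)C(C)(C)C | intermediate
9 | (R,Z)-4-[3,4-bis(TBSO)-5-methoxyphenyl]-4-[5-(1,3-dioxolan-2-yl)-2-hydroxy-3-methoxyphenoxy]but-2-en-1-yl acetate | COc1cc([C@H](Oc2cc(C3OCCO3)cc(OC)c2O)/C=C\COC(C)=O)cc(O[Si](C)(C)C(C)(C)C)c1O[Si](C)(C)C(C)(C)C | intermediate
10 | cis-(2S,3R)-2-[3,4-bis(TBSO)-5-methoxyphenyl]-7-(1,3-dioxolan-2-yl)-5-methoxy-3-vinyl-2,3-dihydro-1,4-benzodioxine | COc1cc([C@@H]2Oc3cc(C4OCCO4)cc(OC)c3O[C@@H]2C=C)cc(O[Si](C)(C)C(C)(C)C)c1O[Si](C)(C)C(C)(C)C | intermediate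
11 | cis-(2S,3S)-2-[3,4-bis(TBSO)-5-methoxyphenyl]-7-(1,3-dioxolan-2-yl)-5-methoxy-2,3-dihydro-1,4-benzodioxine-3-carbaldehyde (same geometry as 10; the descriptor at C3 changes because CHO outranks C2) | COc1cc([C@@H]2Oc3cc(C4OCCO4)cc(OC)c3O[C@@H]2C=O)cc(O[Si](C)(C)C(C)(C)C)c1O[Si](C)(C)C(C)(C)C | intermediate
12 | cis-(2S,3R)-2-[3,4-bis(TBSO)-5-methoxyphenyl]-7-(1,3-dioxolan-2-yl)-3-(hydroxymethyl)-5-methoxy-2,3-dihydro-1,4-benzodioxine | COc1cc([C@@H]2Oc3cc(C4OCCO4)cc(OC)c3O[C@@H]2CO)cc(O[Si](C)(C)C(C)(C)C)c1O[Si](C)(C)C(C)(C)C | intermediate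
13 | cis-(2S,3R)-2-[3,4-bis(TBSO)-5-methoxyphenyl]-3-(hydroxymethyl)-5-methoxy-2,3-dihydro-1,4-benzodioxine-7-carbaldehyde | COc1cc([C@@H]2Oc3cc(C=O)cc(OC)c3O[C@@H]2CO)cc(O[Si](C)(C)C(C)(C)C)c1O[Si](C)(C)C(C)(C)C | intermediate
14 | methyl (triphenylphosphoranylidene)acetate | COC(=O)C=P(c1ccccc1)(c1ccccc1)c1ccccc1 | starting material
15 | methyl (E)-3-{cis-(2S,3R)-2-[3,4-bis(TBSO)-5-methoxyphenyl]-3-(hydroxymethyl)-5-methoxy-2,3-dihydro-1,4-benzodioxin-7-yl}acrylate | COc1cc([C@@H]2Oc3cc(/C=C/C(=O)OC)cc(OC)c3O[C@@H]2CO)cc(O[Si](C)(C)C(C)(C)C)c1O[Si](C)(C)C(C)(C)C | intermediate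
16 | (E)-3-{cis-(2S,3R)-2-[3,4-bis(TBSO)-5-methoxyphenyl]-3-(hydroxymethyl)-5-methoxy-2,3-dihydro-1,4-benzodioxin-7-yl}prop-2-en-1-ol | COc1cc([C@@H]2Oc3cc(/C=C/CO)cc(OC)c3O[C@@H]2CO)cc(O[Si](C)(C)C(C)(C)C)c1O[Si](C)(C)C(C)(C)C | intermediate
17 | 5-{(2S,3R)-3-(hydroxymethyl)-7-[(E)-3-hydroxyprop-1-en-1-yl]-5-methoxy-2,3-dihydro-1,4-benzodioxin-2-yl}-3-methoxybenzene-1,2-diol (CNP0174261.1) | COc1cc([C@@H]2Oc3cc(/C=C/CO)cc(OC)c3O[C@@H]2CO)cc(O)c1O | target

Total step count: 13.
Longest linear sequence: 11 steps (steps 3–13 from 5-hydroxyvanillin; the B-ring branch, steps 1, 2 and 5–13, is equally long).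

Steps most likely to fail

1. Step 8. Facial selection at the π-allyl may follow the substrate instead of the ligand and close the ring trans. Cyclisation from the first-formed anti complex may also outrun its equilibration, or the product may re-ionise and drift to the more stable trans isomer. The fallback replaces the dynamic π-allyl by a stereospecific epoxide opening; it sets out from 7 and comes back to the route at 12. Lindlar semi-hydrogenation of 7 (H2, quinoline, EtOAc) should give the (Z)-allylic acetate with the O-allyl group retained F1, and DIBAL-H at −78 °C should free the (Z)-allylic alcohol F2. Sharpless asymmetric epoxidation with stoichiometric Ti(OiPr)4/L-(+)-DIPT and t-BuOOH (4 Å MS, CH2Cl2, −20 °C) should then place the oxygen under reagent control to give the (2S,3R)-cis-epoxy alcohol F3. Pd(PPh3)4/morpholine should remove the allyl group to give the epoxy phenol F4. Ti(OiPr)4 should then promote 6-exo attack of the phenol on the epoxide carbon next to the benzylic centre (C3-selective opening of a 2,3-epoxy alcohol) with inversion, which fixes the cis ring in the benzodioxane diol F5. NaIO4 (THF/H2O, 0 °C) should cleave the glycol to aldehyde 11, which is reduced at once with NaBH4 to 12.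

2. Step 5. The oxyphosphonium of the electron-rich benzylic, propargylic alcohol may ionise, so that inversion is incomplete and enantiopurity is lost, or the hindered phenol may react too slowly. The fallback forms the C–O bond by an enantioconvergent, catalyst-controlled substitution that uses the ionisation instead of fighting it; it sets out from 4 (with 3 as the nucleophile) and comes back at 7, which also makes step 4 unnecessary. Ethynylmagnesium bromide (THF, −78 → 0 °C) should add to 4 to give the racemic propargylic alcohol F6, and Ac2O/Et3N/DMAP its acetate F7. Copper-catalysed asymmetric propargylic etherification of F7 with phenol 3 (CuOTf, chiral pybox, i-Pr2NEt, low temperature, via a copper allenylidene) should give the (R)-terminal-alkyne aryl ether F8. Lithiation of the alkyne (n-BuLi, THF, −78 °C) and paraformaldehyde should give the primary propargylic alcohol F9, and Ac2O/pyridine then gives 7.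

3. Step 4. Facial discrimination in the alkynyl transfer may be incomplete, or addition to the electron-rich aldehyde may be slow, leaving 6 with too low an enantiomeric purity for a route that has no later upgrade. The fallback replaces catalytic C–C bond formation by a reagent-controlled ketone reduction; it sets out from 6 of insufficient purity and comes back at 6. MnO2 (CH2Cl2, rt) should oxidise the activated alcohol to the ynone F10, and Midland reduction with (R)-Alpine-Borane (alkynyl as the small group; THF or neat, rt) should return (R)-6.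

Further compounds
F1 | step 8 | (R,Z)-4-[3,4-bis(TBSO)-5-methoxyphenyl]-4-[2-(allyloxy)-5-(1,3-dioxolan-2-yl)-3-methoxyphenoxy]but-2-en-1-yl acetate | COc1cc([C@H](Oc2cc(C3OCCO3)cc(OC)c2OCC=C)/C=C\COC(C)=O)cc(O[Si](C)(C)C(C)(C)C)c1O[Si](C)(C)C(C)(C)C
F2 | step 8 | (R,Z)-4-[3,4-bis(TBSO)-5-methoxyphenyl]-4-[2-(allyloxy)-5-(1,3-dioxolan-2-yl)-3-methoxyphenoxy]but-2-en-1-ol | COc1cc([C@H](Oc2cc(C3OCCO3)cc(OC)c2OCC=C)/C=C\CO)cc(O[Si](C)(C)C(C)(C)C)c1O[Si](C)(C)C(C)(C)C
F3 | step 8 | {(2S,3R)-3-[(S)-[3,4-bis(TBSO)-5-methoxyphenyl][2-(allyloxy)-5-(1,3-dioxolan-2-yl)-3-methoxyphenoxy]methyl]oxiran-2-yl}methanol | COc1cc([C@H](Oc2cc(C3OCCO3)cc(OC)c2OCC=C)[C@H]4O[C@H]4CO)cc(O[Si](C)(C)C(C)(C)C)c1O[Si](C)(C)C(C)(C)C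
F4 | step 8 | {(2S,3R)-3-[(S)-[3,4-bis(TBSO)-5-methoxyphenyl][5-(1,3-dioxolan-2-yl)-2-hydroxy-3-methoxyphenoxy]methyl]oxiran-2-yl}methanol | COc1cc([C@H](Oc2cc(C3OCCO3)cc(OC)c2O)[C@H]4O[C@H]4CO)cc(O[Si](C)(C)C(C)(C)C)c1O[Si](C)(C)C(C)(C)C
F5 | step 8 | (S)-1-{cis-(2S,3R)-2-[3,4-bis(TBSO)-5-methoxyphenyl]-7-(1,3-dioxolan-2-yl)-5-methoxy-2,3-dihydro-1,4-benzodioxin-3-yl}ethane-1,2-diol | COc1cc([C@@H]2Oc3cc(C4OCCO4)cc(OC)c3O[C@@H]2[C@@H](O)CO)cc(O[Si](C)(C)C(C)(C)C)c1O[Si](C)(C)C(C)(C)C
F6 | step 5 | rac-1-[3,4-bis(TBSO)-5-methoxyphenyl]prop-2-yn-1-ol | COc1cc(C(O)C#C)cc(O[Si](C)(C)C(C)(C)C)c1O[Si](C)(C)C(C)(C)C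
F7 | step 5 | rac-1-[3,4-bis(TBSO)-5-methoxyphenyl]prop-2-yn-1-yl acetate | COc1cc(C(OC(C)=O)C#C)cc(O[Si](C)(C)C(C)(C)C)c1O[Si](C)(C)C(C)(C)C
F8 | step 5 | (R)-2-{4-(allyloxy)-3-[1-(3,4-bis(TBSO)-5-methoxyphenyl)prop-2-yn-1-yloxy]-5-methoxyphenyl}-1,3-dioxolane | COc1cc([C@H](Oc2cc(C3OCCO3)cc(OC)c2OCC=C)C#C)cc(O[Si](C)(C)C(C)(C)C)c1O[Si](C)(C)C(C)(C)C
F9 | step 5 | (S)-4-[3,4-bis(TBSO)-5-methoxyphenyl]-4-[2-(allyloxy)-5-(1,3-dioxolan-2-yl)-3-methoxyphenoxy]but-2-yn-1-ol | COc1cc([C@H](Oc2cc(C3OCCO3)cc(OC)c2OCC=C)C#CCO)cc(O[Si](C)(C)C(C)(C)C)c1O[Si](C)(C)C(C)(C)C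
F10 | step 4 | 4-[3,4-bis(TBSO)-5-methoxyphenyl]-4-oxobut-2-yn-1-yl acetate | COc1cc(C(=O)C#CCOC(C)=O)cc(O[Si](C)(C)C(C)(C)C)c1O[Si](C)(C)C(C)(C)C
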